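Lignan numbering is used throughout: C7/C7' are the aryl-bearing OCH carbons, C8/C8' the ring-fusion CH carbons, C9/C9' the OCH2 carbons, and the unprimed half carries the 4-hydroxy-3-methoxyphenyl group. Ring A is C7–O–C9'–C8'–C8 and ring B is C7'–O–C9–C8–C8'.

## The problem

The target 16 is a 2,6-diaryl-3,7-dioxabicyclo[3.3.0]octane in which rings A and B are cis-fused across C8–C8' and both aryl groups are exo (7S,7'S,8R,8'R). The two aryl groups differ (4-hydroxy-3-methoxyphenyl on C7, 3-hydroxy-4,5-dimethoxyphenyl on C7'), so dimerizing a single phenylpropanoid cannot give it and each half has to be brought in separately. C8 and C8' are unactivated CH centres that cannot be corrected once made, so their absolute configuration has to come from an enantioselective step. C7 and C7' are benzylic ether carbons that can be formed last: a planar benzylic cation next to C8 or C8' closes to the five-membered ether with the aryl trans to the neighbouring ring bond. The same benzylic C–O bonds are the fragile part of the molecule: acid ionizes them and scrambles exo and endo aryl groups, and hydrogenolysis can open them. The two phenols will not tolerate oxidants or Lewis acids and must stay masked to the end. The enabling feature is that C9–C8–C8'–C9' maps onto a fumaric acid unit, while C7 and C7', each carrying one aryl group, are the termini of a 1,4-diarylbutadiene whose two inner carbons are absent from the target and can leave as CO2.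

## Retrosynthesis

**16 from 15.** The two phenolic O–H bonds are traced to benzyl ethers in furofuran 15. Benzyl is chosen over silyl, acyl or allyl groups because it has to pass a strong Lewis acid, LiAlH4, OsO4/NaIO4, hydroxide and an anode. The forward step must cleave two aryl benzyl ethers faster than the two ring benzylic C–O bonds.

**15 from 14 and 13.** Both benzylic C–O bonds (C7–O9' and C7'–O9) are cut, and C7 and C7' each receive a carboxylate, giving the acyclic bis(γ-hydroxy arylacetate) 14. The other possible cut, at the C9–O bonds, would demand defined carbinol centres at C7 and C7' in an acyclic precursor. The chosen cut leaves only C8 and C8' to be controlled, because oxidative loss of CO2 gives para-alkoxybenzyl cations that the hydroxymethyl groups capture. The free hydroxy acid would lactonize, so 14 is generated from its stable bis-lactone 13 and used as the salt. The forward reaction must decarboxylate twice, close two five-membered rings and place both aryl groups exo.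

**13 from 12 and 9.** The two carboxyl carbons of 13 are joined to each other, which turns the chain C7–C8–C8'–C7' into the cyclohexene diol 9. The acyclic stereochemical problem thereby becomes a cyclic one. The forward sequence is alkene cleavage under conditions that spare electron-rich arenes (OsO4/NaIO4 through tetrol 10 and dialdehyde 11, which closes to bis-lactol 12), then lactol oxidation.

**9 from 8.** The two hydroxymethyl groups are taken back to the methyl esters of 8. The esters are what make the dienophile reactive and give the catalyst a binding site.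

**8 from 6 and 7.** The C7–C8 and C7'–C8' bonds are cut in a retro-[4+2], giving diene 6 and dimethyl fumarate 7. A cis dienophile such as a maleate is the wrong choice: in the cis-fused bicycle C7 lies over C9' and C9 over C7', which in a six-membered ring containing C7, C8, C8' and C7' puts C9 and C9' on opposite faces. Only the absolute sense of this trans pair has to be controlled, by a chiral Lewis acid on the fumarate. The forward reaction asks for reactivity from a sluggish 1,4-diaryl diene and for one π-face of 7.

**6 from 5 and 3, and their sources.** The C7=C double bond of 6 is cut (Horner–Wadsworth–Emmons) into benzylic phosphonate 5 and enal 3. Phosphonate 5 comes in one step from the commercial benzylic alcohol 4. Enal 3 comes by two-carbon Wittig homologation of aldehyde 2, the benzyl ether of commercial 3-hydroxy-4,5-dimethoxybenzaldehyde 1.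

## Roads not taken

Alternative 1: The cut is the C9–O bond of a ring B lactone. A Baeyer–Villiger monooxygenase of the cyclohexanone monooxygenase type (flavin, NADPH, O2) would insert oxygen between the carbonyl carbon and the methylene of fused cyclobutanone A2 to give furofuranone A1.
- Merits: enzymatic oxygen insertion is often highly enantioselective, runs in water at ambient temperature, and gives a lactone of the type that is an established entry to unsymmetrical furofurans. C7 is set on a rigid bicycle and never passes through a cation, which is better than the chosen plan on that point.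
- Weak points: insertion on the methylene side runs against the intrinsic migratory preference, so the enzyme must override it, and with racemic fused cyclobutanones such enzymes commonly send the two enantiomers to different regioisomers. A2 is bulky for the active site and needs its own multistep synthesis. A1 carries only one aryl group, so the 3-hydroxy-4,5-dimethoxyphenyl unit would still have to be added to the lactone carbonyl and the resulting hemiketal reduced with a Lewis acid next to an ionizable benzylic ether.
- Comparison: the chosen plan has both aryl groups in place before its key step, sets C8 and C8' in one catalytic operation and needs no enzyme screening. Its price is that C7 and C7' are made by cation capture.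

Alternative 2: The cut removes C7–O (ring A), C8–C9 and C9–O (ring B) at once. PdCl2 (divalent palladium) with CuCl2 under CO would add the primary hydroxyl of styrenyl diol A4 to the benzylic alkene carbon, insert CO into the C8–Pd bond and close the lactone with the C7' hydroxyl, giving A3.
- Merits: both rings and three bonds form in one step, C9 comes from CO, no carbon is wasted and both aryl groups are already present. In convergence and atom economy this road is better than the chosen one.
- Weak points: the alkoxide must attack the styrene in a 5-endo sense, whereas the well-established closures of this reaction type are 5-exo and give the isomeric 2,6-dioxa skeleton. β-Hydride elimination from the C8–Pd intermediate competes with CO insertion. A4 needs two stereocentres from a separate asymmetric aldol sequence. A3 still holds a C9 carbonyl, and reducing it to CH2 takes two steps, the second with a Lewis acid on a benzylic ether.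
- Comparison: the chosen plan sets against this a key step of a well-documented type, ordinary flanking steps and a ring closure that ends at the ether oxidation level.

Alternative 3: The cut is O–C7 and C8–C8' of ring A. Pd2(dba)3 (zerovalent palladium) with a chiral phosphine would open 2-ethenyloxirane A7 to an alkoxide/π-allyl zwitterion that adds to benzylidene malonate A6 and closes to vinyl tetrahydrofuran A5.
- Merits: the step is catalytic and neutral, the partners are cheap, and C7 and C8' are set directly. It is milder than the chosen key step.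
- Weak points: only ring A is formed. C8 is a quaternary gem-diester that must be mono-decarboxylated, which leaves the C8 configuration to thermodynamics, and then reduced. The vinyl group must be cut to an aldehyde, the second aryl group added with diastereocontrol and ring B closed. The electron-rich A6 is a poor acceptor and the oxa-Michael step is reversible, which threatens C7.
- Comparison: this is the longest road after its key step. The chosen plan fixes C8 and C8' together and carries both aryl groups from the start, at the cost of two sacrificial carbons and a less certain cycloaddition.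

Key step: step 5

Assumption: the catalyst from (R)-α,α-diphenylprolinol is taken to expose the fumarate face that leads to the (1R,2R) adduct 8, by analogy with the α-C–H···O binding model for unsaturated esters; if the sense proves opposite, the catalyst from (S)-α,α-diphenylprolinol is used and nothing else changes.

Remark: from step 5 to step 8 each numbered compound stands for a material that also contains its isomers at the aryl-bearing carbons (and, for 12, at the lactol carbons); names and SMILES define these centres only where stated, and all isomers converge in step 9.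

## Route

Step 1
Reactants: 1 3-hydroxy-4,5-dimethoxybenzaldehyde
Product: 2 3-(benzyloxy)-4,5-dimethoxybenzaldehyde
Conditions: BnBr, K2CO3, DMF, 60 °C
Reagents that add atoms: benzyl bromide BrCc1ccccc1
Why: Williamson ether synthesis: the phenoxide displaces bromide from the primary benzylic halide, and the aldehyde is inert to carbonate.

Step 2
Reactants: 2 3-(benzyloxy)-4,5-dimethoxybenzaldehyde
Product: 3 (E)-3-[3-(benzyloxy)-4,5-dimethoxyphenyl]prop-2-enal
Conditions: Ph3P=CHCHO (1.1 equiv), toluene, 80 °C
Reagents that add atoms: (triphenylphosphoranylidene)acetaldehyde O=CC=P(c1ccccc1)(c1ccccc1)c1ccccc1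
Why: Wittig olefination with the stabilized formylmethylene ylide, which should give the E-enal; only a small excess of ylide is used so that the product enal is not homologated a second time.

Step 3
Reactants: 4 [4-(benzyloxy)-3-methoxyphenyl]methanol
Product: 5 diethyl {[4-(benzyloxy)-3-methoxyphenyl]methyl}phosphonate
Conditions: P(OEt)3, ZnI2, toluene, reflux
Reagents that add atoms: triethyl phosphite CCOP(OCC)OCC
Why: One-flask ZnI2-mediated Michaelis–Arbuzov reaction of a benzylic alcohol: the electron-rich benzylic C–O bond is activated by ZnI2, the phosphite attacks the benzylic carbon and iodide dealkylates the phosphonium ion.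

Step 4
Reactants: 5 diethyl {[4-(benzyloxy)-3-methoxyphenyl]methyl}phosphonate; 3 (E)-3-[3-(benzyloxy)-4,5-dimethoxyphenyl]prop-2-enal
Product: 6 (1E,3E)-1-[4-(benzyloxy)-3-methoxyphenyl]-4-[3-(benzyloxy)-4,5-dimethoxyphenyl]buta-1,3-diene
Conditions: KOtBu, THF, 0 °C to rt (phosphonate deprotonated first, then 3 added)
Reagents that add atoms: none
Why: Horner–Wadsworth–Emmons olefination of a benzylic phosphonate anion with a non-enolizable enal; reversible addition and syn-elimination of phosphate should give the new double bond E, and the E alkene of 3 is untouched.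

Step 5
Reactants: 6 (1E,3E)-1-[4-(benzyloxy)-3-methoxyphenyl]-4-[3-(benzyloxy)-4,5-dimethoxyphenyl]buta-1,3-diene; 7 dimethyl fumarate
Product: 8 dimethyl (1R,2R,3R,6S)-3-[3-(benzyloxy)-4,5-dimethoxyphenyl]-6-[4-(benzyloxy)-3-methoxyphenyl]cyclohex-4-ene-1,2-dicarboxylate
Conditions: (R)-o-tolyl-oxazaborolidine from (R)-α,α-diphenylprolinol and (o-TolBO)3 (20 mol%), HNTf2 (18 mol%), 7 (2 equiv), CH2Cl2, −20 to 0 °C
Reagents that add atoms: none
Why: The N-protonated oxazaborolidine binds one ester carbonyl of 7 at boron, with the fumarate α-C–H held by the ring oxygen, which lowers the LUMO and leaves one π-face open while an aryl group of the catalyst covers the other; the s-cis diene 6 adds to the open face in a concerted, asynchronous, suprafacial [4+2] cycloaddition. The closest known reactions are the oxazaborolidinium-catalysed Diels–Alder additions of fumarate diesters to butadiene, isoprene and cyclopentadiene. The cyclohexene ring is closed by the cycloaddition itself, the C7–C8 and C7'–C8' bonds forming together across the diene termini. C8 and C8' (C1 and C2 of 8) are trans because the E geometry of 7 is transferred suprafacially, and their absolute configuration is set by the catalyst; because 7 is C2h-symmetric, binding at either carbonyl exposes the same face. C7 and C7' (C6 and C3 of 8) are cis to each other because both aryl groups are outside substituents of the E,E-diene. The only selectivity the route needs is the π-facial one on 7: the two endo/exo orientations of the unsymmetrical diene give 8 and its isomer in which the aryl groups have changed places relative to the esters, both with the same C8/C8' configuration, and they are carried on together. The acid is kept slightly below the oxazaborolidine so that no free HNTf2 is left to oligomerize the electron-rich diene.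

Step 6
Reactants: 8 dimethyl (1R,2R,3R,6S)-3-[3-(benzyloxy)-4,5-dimethoxyphenyl]-6-[4-(benzyloxy)-3-methoxyphenyl]cyclohex-4-ene-1,2-dicarboxylate
Product: 9 [(1R,2R,3R,6S)-3-[3-(benzyloxy)-4,5-dimethoxyphenyl]-6-[4-(benzyloxy)-3-methoxyphenyl]cyclohex-4-ene-1,2-diyl]dimethanol
Conditions: LiAlH4, THF, 0 °C to rt
Reagents that add atoms: none
Why: Hydride reduction of both esters to primary alcohols; the alkene, the benzyl ethers and the ring stereocentres are not affected.

Step 7
Reactants: 9 [(1R,2R,3R,6S)-3-[3-(benzyloxy)-4,5-dimethoxyphenyl]-6-[4-(benzyloxy)-3-methoxyphenyl]cyclohex-4-ene-1,2-diyl]dimethanol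
Product: 12 (3S,3'S)-4-[3-(benzyloxy)-4,5-dimethoxyphenyl]-4'-[4-(benzyloxy)-3-methoxyphenyl]-[3,3'-bioxolane]-5,5'-diol (bis-lactol; anomers and aryl-carbon epimers), via tetrol 10 (not isolated), via dialdehyde 11 (not isolated)
Conditions: OsO4 (2 mol%), NaIO4 (4 equiv), 2,6-lutidine, dioxane/H2O 3:1, rt
Reagents that add atoms: osmium tetroxide O=[Os](=O)(=O)=O (oxygen donor, turned over by sodium periodate [Na+].[O-]I(=O)(=O)=O)
Why: Lemieux–Johnson oxidation: syn-dihydroxylation of the ring alkene gives 10, periodate cleaves the glycol to dialdehyde 11, and each formyl group is trapped by the hydroxymethyl group on the adjacent carbon as a five-membered lactol. C8 and C8' are not enolizable and keep their configuration; the stereochemistry at the aryl-bearing and lactol carbons is immaterial.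

Step 8
Reactants: 12 (3S,3'S)-4-[3-(benzyloxy)-4,5-dimethoxyphenyl]-4'-[4-(benzyloxy)-3-methoxyphenyl]-[3,3'-bioxolane]-5,5'-diol
Product: 13 (3S,3'S)-4-[3-(benzyloxy)-4,5-dimethoxyphenyl]-4'-[4-(benzyloxy)-3-methoxyphenyl]-[3,3'-bioxolane]-5,5'-dione (bis-γ-lactone)
Conditions: nPr4N[RuO4] (5 mol%), N-methylmorpholine N-oxide, 4 Å MS, CH2Cl2, rt
Reagents that add atoms: none
Why: Ley–Griffith oxidation of lactols to γ-lactones; benzyl ethers and alkoxyarenes tolerate perruthenate, and the bis-lactone is a neutral, stable store for the two carboxyl carbons.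

Step 9
Reactants: 13 (3S,3'S)-4-[3-(benzyloxy)-4,5-dimethoxyphenyl]-4'-[4-(benzyloxy)-3-methoxyphenyl]-[3,3'-bioxolane]-5,5'-dione
Product: 15 (1S,3aR,4S,6aR)-1-[4-(benzyloxy)-3-methoxyphenyl]-4-[3-(benzyloxy)-4,5-dimethoxyphenyl]tetrahydro-1H,3H-furo[3,4-c]furan, via dipotassium dicarboxylate 14 (not isolated)
Conditions: KOH (2.2 equiv), MeCN/H2O 4:1, 40 °C; then graphite anode, Pt cathode, undivided cell, constant current (about 4.5 F/mol), 5–10 °C
Reagents that add atoms: none
Why: Hydroxide opens both α-aryl lactones to the bis(γ-hydroxy carboxylate) 14, which cannot relactonize in the basic medium; Hofer–Moest (non-Kolbe) anodic oxidation then removes CO2 from each arylacetate and oxidizes the benzylic radical on to a para-alkoxy-stabilized cation, the reaction type by which arylacetic acids are converted into benzylic ethers. Each cation is trapped by the hydroxymethyl group on the far fusion carbon (O9' at C7, O9 at C7'; the near one would give an oxetane), and the kinetically controlled five-membered closure should place each aryl trans to the substituent on the adjacent fusion carbon, that is exo, while C8 and C8' are untouched.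

Step 10
Reactants: 15 (1S,3aR,4S,6aR)-1-[4-(benzyloxy)-3-methoxyphenyl]-4-[3-(benzyloxy)-4,5-dimethoxyphenyl]tetrahydro-1H,3H-furo[3,4-c]furan
Product: 16 5-[(1S,3aR,4S,6aR)-4-(4-hydroxy-3-methoxyphenyl)tetrahydro-1H,3H-furo[3,4-c]furan-1-yl]-2,3-dimethoxyphenol
Conditions: H2 (1 atm), Pd/C (10 wt%), EtOAc, rt, stopped at full conversion
Reagents that add atoms: none
Why: Catalytic hydrogenolysis of the two aryl benzyl ethers, which is faster than cleavage of the dialkyl benzylic C–O bonds of the furofuran in a neutral aprotic solvent; no stereocentre is involved.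

## Compound list

1 | 3-hydroxy-4,5-dimethoxybenzaldehyde | COc1cc(C=O)cc(O)c1OC | starting material
2 | 3-(benzyloxy)-4,5-dimethoxybenzaldehyde | COc1cc(C=O)cc(OCc2ccccc2)c1OC | intermediate
3 | (E)-3-[3-(benzyloxy)-4,5-dimethoxyphenyl]prop-2-enal | COc1cc(/C=C/C=O)cc(OCc2ccccc2)c1OC | intermediate
4 | [4-(benzyloxy)-3-methoxyphenyl]methanol | COc1cc(CO)ccc1OCc1ccccc1 | starting material
5 | diethyl {[4-(benzyloxy)-3-methoxyphenyl]methyl}phosphonate | CCOP(=O)(Cc1ccc(OCc2ccccc2)c(OC)c1)OCC | intermediate
6 | (1E,3E)-1-[4-(benzyloxy)-3-methoxyphenyl]-4-[3-(benzyloxy)-4,5-dimethoxyphenyl]buta-1,3-diene | COc1cc(ccc1OCc1ccccc1)/C=C/C=C/c1cc(OCc2ccccc2)c(OC)c(OC)c1 | intermediate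
7 | dimethyl fumarate | COC(=O)/C=C/C(=O)OC | starting material
8 | dimethyl (1R,2R,3R,6S)-3-[3-(benzyloxy)-4,5-dimethoxyphenyl]-6-[4-(benzyloxy)-3-methoxyphenyl]cyclohex-4-ene-1,2-dicarboxylate (accompanied by its 3,6-cis orientation isomer of the same C1/C2 configuration) | COc1cc(ccc1OCc1ccccc1)[C@H]1C=C[C@@H](c2cc(OCc3ccccc3)c(OC)c(OC)c2)[C@@H](C(=O)OC)[C@@H]1C(=O)OC | intermediate
9 | [(1R,2R,3R,6S)-3-[3-(benzyloxy)-4,5-dimethoxyphenyl]-6-[4-(benzyloxy)-3-methoxyphenyl]cyclohex-4-ene-1,2-diyl]dimethanol | COc1cc(ccc1OCc1ccccc1)[C@H]1C=C[C@@H](c2cc(OCc3ccccc3)c(OC)c(OC)c2)[C@@H](CO)[C@@H]1CO | intermediate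
10 | 3-[3-(benzyloxy)-4,5-dimethoxyphenyl]-6-[4-(benzyloxy)-3-methoxyphenyl]-4,5-bis(hydroxymethyl)cyclohexane-1,2-diol (cis-1,2-diol on either face; C3 to C6 as in 9) | COc1cc(ccc1OCc1ccccc1)[C@H]1C(O)C(O)[C@@H](c2cc(OCc3ccccc3)c(OC)c(OC)c2)[C@@H](CO)[C@@H]1CO | intermediate (not isolated)
11 | (3S,4S)-2-[3-(benzyloxy)-4,5-dimethoxyphenyl]-5-[4-(benzyloxy)-3-methoxyphenyl]-3,4-bis(hydroxymethyl)hexanedial | COc1cc(ccc1OCc1ccccc1)C(C=O)[C@@H](CO)[C@H](CO)C(C=O)c1cc(OCc2ccccc2)c(OC)c(OC)c1 | intermediate (not isolated)
12 | (3S,3'S)-4-[3-(benzyloxy)-4,5-dimethoxyphenyl]-4'-[4-(benzyloxy)-3-methoxyphenyl]-[3,3'-bioxolane]-5,5'-diol | COc1cc(ccc1OCc1ccccc1)C1C(O)OC[C@H]1[C@@H]1COC(O)C1c1cc(OCc2ccccc2)c(OC)c(OC)c1 | intermediate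
13 | (3S,3'S)-4-[3-(benzyloxy)-4,5-dimethoxyphenyl]-4'-[4-(benzyloxy)-3-methoxyphenyl]-[3,3'-bioxolane]-5,5'-dione | COc1cc(ccc1OCc1ccccc1)C1C(=O)OC[C@H]1[C@@H]1COC(=O)C1c1cc(OCc2ccccc2)c(OC)c(OC)c1 | intermediate
14 | dipotassium (3S,4S)-2-[3-(benzyloxy)-4,5-dimethoxyphenyl]-5-[4-(benzyloxy)-3-methoxyphenyl]-3,4-bis(hydroxymethyl)hexanedioate | COc1cc(ccc1OCc1ccccc1)C(C(=O)[O-])[C@@H](CO)[C@H](CO)C(C(=O)[O-])c1cc(OCc2ccccc2)c(OC)c(OC)c1.[K+].[K+] | intermediate (not isolated)
15 | (1S,3aR,4S,6aR)-1-[4-(benzyloxy)-3-methoxyphenyl]-4-[3-(benzyloxy)-4,5-dimethoxyphenyl]tetrahydro-1H,3H-furo[3,4-c]furan | COc1cc([C@H]2OC[C@H]3[C@@H]2CO[C@@H]3c2cc(OCc4ccccc4)c(OC)c(OC)c2)ccc1OCc1ccccc1 | intermediate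
16 | 5-[(1S,3aR,4S,6aR)-4-(4-hydroxy-3-methoxyphenyl)tetrahydro-1H,3H-furo[3,4-c]furan-1-yl]-2,3-dimethoxyphenol | COc1cc([C@H]2OC[C@H]3[C@@H]2CO[C@@H]3c2cc(O)c(OC)c(OC)c2)ccc1O | target

## Step count and least certain steps

Total: 10 steps. Longest linear sequence: 9 steps (1, 2, 4 to 10); step 3 is a one-step branch.

**Step 5 (key step).** The 1,4-diaryl diene may react too slowly at the low temperature that facial selectivity needs, because the aryl termini hinder bond formation. Raising the temperature risks lower enantioselectivity and acid-initiated oligomerization of the electron-rich diene, and the diester product can hold back the catalyst. Fallback: from 6, an Et2AlCl-promoted cycloaddition with bis[(1S,2R,5S)-menthyl] fumarate in toluene would use a stoichiometric Lewis acid for reactivity and the auxiliary for face control, giving the bis(menthyl) ester F1. Reduction of F1 with LiAlH4 releases menthol and rejoins the route at diol 9. The (1S,2R,5S)-menthyl ester is taken to lead to the (1R,2R) series; if it does not, the ester of the enantiomeric menthol is used.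

**Step 9.** Several processes can divert the cations:
- over-oxidation at the anode of the alkoxyarenes or of the benzylic ether C–H bonds of the product;
- capture of the first cation by the remaining carboxylate (a six-membered lactone) or by water instead of the hydroxyl group;
- loss of the C8 or C8' proton from the cation to give a styrene;
- closure with an endo aryl group.

Fallback: from bis-lactol 12 (replacing steps 8 and 9), alkoxy-radical β-fragmentation with PhI(OAc)2/I2 under visible light cleaves each lactol C–C7 bond. The lactol carbon stays as a formate on O9 or O9', and the benzylic carbon ends, after iodine transfer and acetolysis, as an acetate, giving bis(formate) bis(acetate) F2. K2CO3 in MeOH removes all four acyl groups to give tetrol F3. Brief treatment with camphorsulfonic acid in CH2Cl2 at 0 °C closes both ether rings through the benzylic cations, the established closure for such tetrols, and after removal of endo isomers the route is rejoined at 15.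

**Step 10.** Once the phenols are free, hydrogenolytic opening of the ring benzylic C–O bonds may set in before both benzyl ethers are gone. Fallback: the protecting group is exchanged at the bis-lactone stage, where no benzylic C–O bond exists. From 13, H2 and Pd/C give bisphenol F4, and allyl bromide with K2CO3 in acetone gives bis(allyl ether) F5. Saponification and anodic closure as in step 9 give furofuran bis(allyl ether) F6, and Pd(PPh3)4 (zerovalent palladium) with morpholine removes the allyl groups without hydrogen or acid, arriving at 16.

**Step 2.** The product enal may be homologated a second time by the ylide, while the electron-rich aldehyde reacts only slowly. Fallback: from 2, a Horner–Wadsworth–Emmons reaction with triethyl phosphonoacetate and NaH gives cinnamate F7, iBu2AlH reduces it to allylic alcohol F8, and MnO2 oxidizes F8 to enal 3.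

## Further compounds

F1 | step 5 | bis[(1S,2R,5S)-5-methyl-2-(propan-2-yl)cyclohexyl] (1R,2R,3R,6S)-3-[3-(benzyloxy)-4,5-dimethoxyphenyl]-6-[4-(benzyloxy)-3-methoxyphenyl]cyclohex-4-ene-1,2-dicarboxylate | COc1cc(ccc1OCc1ccccc1)[C@H]1C=C[C@@H](c2cc(OCc3ccccc3)c(OC)c(OC)c2)[C@@H](C(=O)O[C@H]2C[C@@H](C)CC[C@@H]2C(C)C)[C@@H]1C(=O)O[C@H]1C[C@@H](C)CC[C@@H]1C(C)C
F2 | step 9 | (2R,3R)-1-[3-(benzyloxy)-4,5-dimethoxyphenyl]-4-[4-(benzyloxy)-3-methoxyphenyl]-2,3-bis[(formyloxy)methyl]butane-1,4-diyl diacetate | COc1cc(ccc1OCc1ccccc1)C(OC(C)=O)[C@@H](COC=O)[C@H](COC=O)C(OC(C)=O)c1cc(OCc2ccccc2)c(OC)c(OC)c1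
F3 | step 9 | (2R,3R)-1-[3-(benzyloxy)-4,5-dimethoxyphenyl]-4-[4-(benzyloxy)-3-methoxyphenyl]-2,3-bis(hydroxymethyl)butane-1,4-diol | COc1cc(ccc1OCc1ccccc1)C(O)[C@@H](CO)[C@H](CO)C(O)c1cc(OCc2ccccc2)c(OC)c(OC)c1
F4 | step 10 | (3S,3'S)-4-(3-hydroxy-4,5-dimethoxyphenyl)-4'-(4-hydroxy-3-methoxyphenyl)-[3,3'-bioxolane]-5,5'-dione | COc1cc(ccc1O)C1C(=O)OC[C@H]1[C@@H]1COC(=O)C1c1cc(O)c(OC)c(OC)c1
F5 | step 10 | (3S,3'S)-4-[3,4-dimethoxy-5-(prop-2-en-1-yloxy)phenyl]-4'-[3-methoxy-4-(prop-2-en-1-yloxy)phenyl]-[3,3'-bioxolane]-5,5'-dione | COc1cc(ccc1OCC=C)C1C(=O)OC[C@H]1[C@@H]1COC(=O)C1c1cc(OCC=C)c(OC)c(OC)c1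
F6 | step 10 | (1S,3aR,4S,6aR)-1-[3-methoxy-4-(prop-2-en-1-yloxy)phenyl]-4-[3,4-dimethoxy-5-(prop-2-en-1-yloxy)phenyl]tetrahydro-1H,3H-furo[3,4-c]furan | COc1cc([C@H]2OC[C@H]3[C@@H]2CO[C@@H]3c2cc(OCC=C)c(OC)c(OC)c2)ccc1OCC=C
F7 | step 2 | ethyl (E)-3-[3-(benzyloxy)-4,5-dimethoxyphenyl]prop-2-enoate | CCOC(=O)/C=C/c1cc(OC)c(OC)c(OCc2ccccc2)c1
F8 | step 2 | (E)-3-[3-(benzyloxy)-4,5-dimethoxyphenyl]prop-2-en-1-ol | OC/C=C/c1cc(OC)c(OC)c(OCc2ccccc2)c1
A1 | alternative 1 | exo-6-[4-(benzyloxy)-3-methoxyphenyl]-3,7-dioxabicyclo[3.3.0]octan-2-one | COc1cc(ccc1OCc1ccccc1)[C@H]1OC[C@@H]2C(=O)OC[C@H]12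
A2 | alternative 1 | exo-2-[4-(benzyloxy)-3-methoxyphenyl]-3-oxabicyclo[3.2.0]heptan-6-one | COc1cc(ccc1OCc1ccccc1)[C@H]1OC[C@@H]2C(=O)C[C@H]12
A3 | alternative 2 | exo,exo-2-[4-(benzyloxy)-3-methoxyphenyl]-6-[3-(benzyloxy)-4,5-dimethoxyphenyl]-3,7-dioxabicyclo[3.3.0]octan-8-one | COc1cc(ccc1OCc1ccccc1)[C@H]1OC[C@H]2[C@@H]1C(=O)O[C@@H]2c1cc(OCc2ccccc2)c(OC)c(OC)c1
A4 | alternative 2 | (1S,2R)-1-[3-(benzyloxy)-4,5-dimethoxyphenyl]-2-[(E)-2-[4-(benzyloxy)-3-methoxyphenyl]ethenyl]propane-1,3-diol | COc1cc(ccc1OCc1ccccc1)/C=C/[C@H](CO)[C@H](O)c1cc(OCc2ccccc2)c(OC)c(OC)c1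
A5 | alternative 3 | dimethyl 2,4-trans-2-[4-(benzyloxy)-3-methoxyphenyl]-4-ethenyloxolane-3,3-dicarboxylate | COc1cc(ccc1OCc1ccccc1)[C@H]1OC[C@H](C=C)C1(C(=O)OC)C(=O)OC
A6 | alternative 3 | dimethyl 2-{[4-(benzyloxy)-3-methoxyphenyl]methylidene}propanedioate | COC(=O)C(=Cc1ccc(OCc2ccccc2)c(OC)c1)C(=O)OC
A7 | alternative 3 | 2-ethenyloxirane (racemic) | C=CC1CO1
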